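**Plan**

1. Ring labels: A = terminal 3,5-dihydroxyphenoxy ring; B = ring with ring A on O1, ring C on O4 and the C-linked phloroglucinol ring F at C3; C = 2,6-dihydroxy ring with ring B on O1 and ring D on O4; D = core ring with oxygens at C1 (to ring C), C2 and C6 (to the two rings E) and C4 (OH); E = the two arm rings, bound through O1 to ring D, each C-linked at C3 to a phloroglucinol ring G.
2. Cuts, backwards: the 22 O–CH3 bonds; ring A–O (Ullmann); C1–O of ring B (Dakin) and O–C4 of ring B (SNAr); C1–O of ring C (Dakin) and O–C4 of ring C (SNAr); the two E–G biaryl bonds (Suzuki); then, in one operation, C1(D)–O and C4(E)–O of both arms (triple Dakin); last the two D–O–E ether bonds (double SNAr).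
3. Enabling feature: on ring D the C1 oxygen lies between the oxygens at C2 and C6 and para to the oxygen at C4, and on each ring E the ether oxygen at C1 is para to the hydroxyl at C4. C1 of ring D and C4 of each ring E can therefore enter as formyl carbons: the ring D formyl activates both ortho fluorides, and the ring E formyl is the aldehyde of syringaldehyde.
4. Forward: bromosyringaldehyde is joined twice to 2,6-difluoro-4-methoxybenzaldehyde, the trialdehyde is oxidised threefold, and the chain then grows outward from the ring D oxygen (ring C, rings G, ring B with ring F, ring A) before global demethylation. No ring is closed; every ring is a purchased arene.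
5. The bromine at C3 of each ring E is kept through the oxidation on purpose. An arm phenol next to the bulky ring G would not be reliably distinguishable from the ring D phenol, whereas an ortho-bromophenol is clearly more acidic and less hindered, so the arms can be capped selectively; ring G replaces bromine afterwards.
6. Stereochemistry: the target has no stereocentre and no configurationally defined axis (every biaryl axis carries a symmetric 2,4,6-trioxygenated ring), so nothing needs control.

Key step: step 3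

Remark: compounds 1, 3, 8, 10 and 19 are taken as purchasable arenes.

**Step 1**
Reactants: 1 syringaldehyde
Product: 2 2-bromo-4-hydroxy-3,5-dimethoxybenzaldehyde
Conditions: Br2 (1.05 equiv), AcOH, rt
Reagents that add atoms: bromine, BrBr
Why: Electrophilic aromatic bromination; C2 (equivalent to C6) is the only free position and is activated ortho and para by the two methoxy groups, and the deactivated monobromide should not react further with one equivalent of bromine.

**Step 2**
Reactants: 2 2-bromo-4-hydroxy-3,5-dimethoxybenzaldehyde (2.3 equiv); 3 2,6-difluoro-4-methoxybenzaldehyde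
Product: 4 2,6-bis(3-bromo-4-formyl-2,6-dimethoxyphenoxy)-4-methoxybenzaldehyde
Conditions: Cs2CO3 (2.5 equiv), DMAc, 120 °C, argon
Reagents that add atoms: none
Why: Twofold nucleophilic aromatic substitution (SNAr); each fluoride of 3 is ortho to the formyl group that stabilises the Meisenheimer adduct, the 4-methoxy group is meta to both reacting carbons, the bromide of 2 sits ortho and para to methoxy donors and is not displaced, and Cs2CO3 with heat compensates for the weakly nucleophilic formyl-phenoxide.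

**Step 3**
Reactants: 4 2,6-bis(3-bromo-4-formyl-2,6-dimethoxyphenoxy)-4-methoxybenzaldehyde
Product: 6 2,6-bis(3-bromo-4-hydroxy-2,6-dimethoxyphenoxy)-4-methoxyphenol, via tris(formate) ester 5 (not isolated)
Conditions: mCPBA (3.6 equiv), CH2Cl2, 0 °C to rt; aqueous Na2S2O3/NaHCO3 wash; then Et3N (cat.), MeOH, rt, argon
Reagents that add atoms: 3-chloroperoxybenzoic acid (mCPBA), O=C(OO)c1cccc(Cl)c1
Why: Dakin-type Baeyer–Villiger oxidation: the peracid adds to each formyl group to give a Criegee adduct, the aryl group migrates from carbon to oxygen with loss of 3-chlorobenzoate, and the three aryl formates of 5 are then cleaved by amine-catalysed methanolysis. The closest known reaction type is the peracid oxidation of alkoxy- and aryloxy-benzaldehydes, ortho-bromo and 2,6-dioxygenated ones included, to phenols. No ring is closed and no stereocentre is formed; the step makes the C1(D)–O bond and the C4(E)–O bonds of both arms. The selectivity needed is aryl over hydride migration at all three sites: on ring D the migrating carbon has two ortho aryloxy groups and a para methoxy group, and on each ring E it has a para aryloxy group and an ortho bromine whose bulk also favours aryl migration. The electron-rich rings should survive because the phenols stay masked as formates until the excess peracid has been washed out, and because no phloroglucinol-type ring G is yet present.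

**Step 4**
Reactants: 6 2,6-bis(3-bromo-4-hydroxy-2,6-dimethoxyphenoxy)-4-methoxyphenol
Product: 7 2,6-bis(3-bromo-2,4,6-trimethoxyphenoxy)-4-methoxyphenol
Conditions: MeI (2.1 equiv), KHCO3 (2.5 equiv), DMF, rt to 40 °C
Reagents that add atoms: iodomethane, CI
Why: Acidity-controlled Williamson O-methylation; each arm hydroxyl is an ortho-bromophenol with two meta methoxy groups and one open ortho position, estimated from substituent effects to be about two pKa units more acidic than the ring D hydroxyl flanked by two aryloxy groups, so the weak base KHCO3 with two equivalents of iodomethane should ionise and alkylate only the arm phenols.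

**Step 5**
Reactants: 7 2,6-bis(3-bromo-2,4,6-trimethoxyphenoxy)-4-methoxyphenol; 8 4-fluoro-2,6-dimethoxybenzaldehyde (1.3 equiv)
Product: 9 4-[2,6-bis(3-bromo-2,4,6-trimethoxyphenoxy)-4-methoxyphenoxy]-2,6-dimethoxybenzaldehyde
Conditions: Cs2CO3 (1.5 equiv), DMSO, 100 °C, argon
Reagents that add atoms: none
Why: SNAr; the fluoride of 8 is para to the formyl group and meta to both methoxy groups, so the Meisenheimer adduct is stabilised, the ring D phenoxide is the only nucleophile in 7, and the unactivated aryl bromides stay.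

**Step 6**
Reactants: 9 4-[2,6-bis(3-bromo-2,4,6-trimethoxyphenoxy)-4-methoxyphenoxy]-2,6-dimethoxybenzaldehyde; 10 (2,4,6-trimethoxyphenyl)boronic acid (5 equiv)
Product: 11 4-{2,6-bis[2,4,6-trimethoxy-3-(2,4,6-trimethoxyphenyl)phenoxy]-4-methoxyphenoxy}-2,6-dimethoxybenzaldehyde
Conditions: Pd(OAc)2 (10 mol %), SPhos (20 mol %), K3PO4, toluene/H2O 10:1, 100 °C
Reagents that add atoms: none
Why: Twofold Suzuki–Miyaura coupling; Pd(OAc)2 with the biaryl phosphine SPhos is an established system for tetra-ortho-substituted biaryls from electron-rich di-ortho-substituted bromides and 2,6-dialkoxyphenylboronic acids, excess 10 offsets protodeboronation, and the hindered aldehyde is inert.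

**Step 7**
Reactants: 11 4-{2,6-bis[2,4,6-trimethoxy-3-(2,4,6-trimethoxyphenyl)phenoxy]-4-methoxyphenoxy}-2,6-dimethoxybenzaldehyde
Product: 13 4-{2,6-bis[2,4,6-trimethoxy-3-(2,4,6-trimethoxyphenyl)phenoxy]-4-methoxyphenoxy}-2,6-dimethoxyphenol, via ring C formate ester 12 (not isolated)
Conditions: 30% aq. H2O2 (1.5 equiv), H2SO4 (cat.), MeOH/CH2Cl2 2:1, rt
Reagents that add atoms: hydrogen peroxide, OO
Why: Acid-catalysed Dakin oxidation; the formyl group lies between two methoxy groups and para to an aryloxy group, so aryl migration is strongly favoured, the formate is methanolysed in the same flask, and hydrogen peroxide without a peracid should leave the trimethoxyphenyl rings G alone.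

**Step 8**
Reactants: 8 4-fluoro-2,6-dimethoxybenzaldehyde
Product: 14 3-bromo-4-fluoro-2,6-dimethoxybenzaldehyde
Conditions: NBS (1.0 equiv), MeCN, rt
Reagents that add atoms: N-bromosuccinimide, O=C1CCC(=O)N1Br
Why: Electrophilic aromatic bromination; C3 (equivalent to C5) is ortho to one methoxy group and para to the other and is the only kind of free position, so one equivalent of NBS should give the monobromide.

**Step 9**
Reactants: 14 3-bromo-4-fluoro-2,6-dimethoxybenzaldehyde; 10 (2,4,6-trimethoxyphenyl)boronic acid (2 equiv)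
Product: 15 4-fluoro-2,6-dimethoxy-3-(2,4,6-trimethoxyphenyl)benzaldehyde
Conditions: Pd(OAc)2 (5 mol %), SPhos (10 mol %), K3PO4, toluene/H2O 10:1, 80 °C
Reagents that add atoms: none
Why: Suzuki–Miyaura coupling; oxidative addition takes place at the C–Br bond only, the C–F bond is untouched, and the two-phase medium should keep hydrolysis of the activated fluoride low.

**Step 10**
Reactants: 13 4-{2,6-bis[2,4,6-trimethoxy-3-(2,4,6-trimethoxyphenyl)phenoxy]-4-methoxyphenoxy}-2,6-dimethoxyphenol; 15 4-fluoro-2,6-dimethoxy-3-(2,4,6-trimethoxyphenyl)benzaldehyde (1.5 equiv)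
Product: 16 4-(4-{2,6-bis[2,4,6-trimethoxy-3-(2,4,6-trimethoxyphenyl)phenoxy]-4-methoxyphenoxy}-2,6-dimethoxyphenoxy)-2,6-dimethoxy-3-(2,4,6-trimethoxyphenyl)benzaldehyde
Conditions: Cs2CO3 (2 equiv), DMSO, 110 °C, argon
Reagents that add atoms: none
Why: SNAr; the fluoride of 15 is para to the formyl group, the 2,6-dimethoxyphenoxide of 13 is a strong nucleophile, and Cs2CO3 in DMSO at elevated temperature should overcome the hindrance by the neighbouring ring F.

**Step 11**
Reactants: 16 4-(4-{2,6-bis[2,4,6-trimethoxy-3-(2,4,6-trimethoxyphenyl)phenoxy]-4-methoxyphenoxy}-2,6-dimethoxyphenoxy)-2,6-dimethoxy-3-(2,4,6-trimethoxyphenyl)benzaldehyde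
Product: 18 4-(4-{2,6-bis[2,4,6-trimethoxy-3-(2,4,6-trimethoxyphenyl)phenoxy]-4-methoxyphenoxy}-2,6-dimethoxyphenoxy)-2,6-dimethoxy-3-(2,4,6-trimethoxyphenyl)phenol, via ring B formate ester 17 (not isolated)
Conditions: 30% aq. H2O2 (1.5 equiv), H2SO4 (cat.), MeOH/CH2Cl2 2:1, rt
Reagents that add atoms: hydrogen peroxide, OO
Why: Acid-catalysed Dakin oxidation as in step 7; the ring B formyl group again lies between two methoxy groups and para to an aryloxy group, which secures aryl migration.

**Step 12**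
Reactants: 18 4-(4-{2,6-bis[2,4,6-trimethoxy-3-(2,4,6-trimethoxyphenyl)phenoxy]-4-methoxyphenoxy}-2,6-dimethoxyphenoxy)-2,6-dimethoxy-3-(2,4,6-trimethoxyphenyl)phenol; 19 1-iodo-3,5-dimethoxybenzene (2 equiv)
Product: 20 3,5-dimethoxyphenyl ether of 18 (the target with all 22 hydroxyl groups as methyl ethers)
Conditions: CuI (20 mol %), picolinic acid (40 mol %), K3PO4 (2 equiv), DMSO, 90 °C, argon
Reagents that add atoms: none
Why: Ullmann diaryl ether synthesis; CuI with picolinic acid and K3PO4 in DMSO is an established system for 2,6-disubstituted phenols and aryl iodides, and the unactivated 3,5-dimethoxyphenyl ring cannot be brought in by SNAr.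

**Step 13**
Reactants: 20 3,5-dimethoxyphenyl ether of 18 (docosa-O-methyl ether of the target)
Product: 21 CNP0117322.0
Conditions: BBr3 (60 equiv), CH2Cl2, −78 °C to rt; then H2O, 0 °C; work-up and chromatography under argon
Reagents that add atoms: none
Why: Lewis acid demethylation of aryl methyl ethers with BBr3; all 22 methoxy groups should be cleaved via aryloxydibromoboranes and bromomethane, while diaryl ether and biaryl bonds are inert to BBr3 at or below room temperature.

**Compound list**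

1 | syringaldehyde (4-hydroxy-3,5-dimethoxybenzaldehyde) | COc1cc(C=O)cc(OC)c1O | starting material
2 | 2-bromo-4-hydroxy-3,5-dimethoxybenzaldehyde | COc1cc(C=O)c(Br)c(OC)c1O | intermediate
3 | 2,6-difluoro-4-methoxybenzaldehyde | COc1cc(F)c(C=O)c(F)c1 | starting material
4 | 2,6-bis(3-bromo-4-formyl-2,6-dimethoxyphenoxy)-4-methoxybenzaldehyde | COc1cc(Oc2c(OC)cc(C=O)c(Br)c2OC)c(C=O)c(Oc2c(OC)cc(C=O)c(Br)c2OC)c1 | intermediate
5 | 2,6-bis[3-bromo-4-(formyloxy)-2,6-dimethoxyphenoxy]-4-methoxyphenyl formate | COc1cc(Oc2c(OC)cc(OC=O)c(Br)c2OC)c(OC=O)c(Oc2c(OC)cc(OC=O)c(Br)c2OC)c1 | intermediate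
6 | 2,6-bis(3-bromo-4-hydroxy-2,6-dimethoxyphenoxy)-4-methoxyphenol | COc1cc(Oc2c(OC)cc(O)c(Br)c2OC)c(O)c(Oc2c(OC)cc(O)c(Br)c2OC)c1 | intermediate
7 | 2,6-bis(3-bromo-2,4,6-trimethoxyphenoxy)-4-methoxyphenol | COc1cc(Oc2c(OC)cc(OC)c(Br)c2OC)c(O)c(Oc2c(OC)cc(OC)c(Br)c2OC)c1 | intermediate
8 | 4-fluoro-2,6-dimethoxybenzaldehyde | COc1cc(F)cc(OC)c1C=O | starting material
9 | 4-[2,6-bis(3-bromo-2,4,6-trimethoxyphenoxy)-4-methoxyphenoxy]-2,6-dimethoxybenzaldehyde | COc1cc(Oc2c(OC)cc(OC)c(Br)c2OC)c(Oc2cc(OC)c(C=O)c(OC)c2)c(Oc2c(OC)cc(OC)c(Br)c2OC)c1 | intermediate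
10 | (2,4,6-trimethoxyphenyl)boronic acid | COc1cc(OC)c(B(O)O)c(OC)c1 | starting material
11 | 4-{2,6-bis[2,4,6-trimethoxy-3-(2,4,6-trimethoxyphenyl)phenoxy]-4-methoxyphenoxy}-2,6-dimethoxybenzaldehyde | COc1cc(Oc2c(OC)cc(OC)c(-c3c(OC)cc(OC)cc3OC)c2OC)c(Oc2cc(OC)c(C=O)c(OC)c2)c(Oc2c(OC)cc(OC)c(-c3c(OC)cc(OC)cc3OC)c2OC)c1 | intermediate
12 | 4-{2,6-bis[2,4,6-trimethoxy-3-(2,4,6-trimethoxyphenyl)phenoxy]-4-methoxyphenoxy}-2,6-dimethoxyphenyl formate | COc1cc(Oc2c(OC)cc(OC)c(-c3c(OC)cc(OC)cc3OC)c2OC)c(Oc2cc(OC)c(OC=O)c(OC)c2)c(Oc2c(OC)cc(OC)c(-c3c(OC)cc(OC)cc3OC)c2OC)c1 | intermediate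
13 | 4-{2,6-bis[2,4,6-trimethoxy-3-(2,4,6-trimethoxyphenyl)phenoxy]-4-methoxyphenoxy}-2,6-dimethoxyphenol | COc1cc(Oc2c(OC)cc(OC)c(-c3c(OC)cc(OC)cc3OC)c2OC)c(Oc2cc(OC)c(O)c(OC)c2)c(Oc2c(OC)cc(OC)c(-c3c(OC)cc(OC)cc3OC)c2OC)c1 | intermediate
14 | 3-bromo-4-fluoro-2,6-dimethoxybenzaldehyde | COc1cc(F)c(Br)c(OC)c1C=O | intermediate
15 | 4-fluoro-2,6-dimethoxy-3-(2,4,6-trimethoxyphenyl)benzaldehyde | COc1cc(F)c(-c2c(OC)cc(OC)cc2OC)c(OC)c1C=O | intermediate
16 | 4-(4-{2,6-bis[2,4,6-trimethoxy-3-(2,4,6-trimethoxyphenyl)phenoxy]-4-methoxyphenoxy}-2,6-dimethoxyphenoxy)-2,6-dimethoxy-3-(2,4,6-trimethoxyphenyl)benzaldehyde | COc1cc(Oc2c(OC)cc(OC)c(-c3c(OC)cc(OC)cc3OC)c2OC)c(Oc2cc(OC)c(Oc3cc(OC)c(C=O)c(OC)c3-c3c(OC)cc(OC)cc3OC)c(OC)c2)c(Oc2c(OC)cc(OC)c(-c3c(OC)cc(OC)cc3OC)c2OC)c1 | intermediate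
17 | 4-(4-{2,6-bis[2,4,6-trimethoxy-3-(2,4,6-trimethoxyphenyl)phenoxy]-4-methoxyphenoxy}-2,6-dimethoxyphenoxy)-2,6-dimethoxy-3-(2,4,6-trimethoxyphenyl)phenyl formate | COc1cc(Oc2c(OC)cc(OC)c(-c3c(OC)cc(OC)cc3OC)c2OC)c(Oc2cc(OC)c(Oc3cc(OC)c(OC=O)c(OC)c3-c3c(OC)cc(OC)cc3OC)c(OC)c2)c(Oc2c(OC)cc(OC)c(-c3c(OC)cc(OC)cc3OC)c2OC)c1 | intermediate
18 | 4-(4-{2,6-bis[2,4,6-trimethoxy-3-(2,4,6-trimethoxyphenyl)phenoxy]-4-methoxyphenoxy}-2,6-dimethoxyphenoxy)-2,6-dimethoxy-3-(2,4,6-trimethoxyphenyl)phenol | COc1cc(Oc2c(OC)cc(OC)c(-c3c(OC)cc(OC)cc3OC)c2OC)c(Oc2cc(OC)c(Oc3cc(OC)c(O)c(OC)c3-c3c(OC)cc(OC)cc3OC)c(OC)c2)c(Oc2c(OC)cc(OC)c(-c3c(OC)cc(OC)cc3OC)c2OC)c1 | intermediate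
19 | 1-iodo-3,5-dimethoxybenzene | COc1cc(I)cc(OC)c1 | starting material
20 | 3,5-dimethoxyphenyl ether of 18 (docosa-O-methyl ether of the target) | COc1cc(Oc2c(OC)cc(OC)c(-c3c(OC)cc(OC)cc3OC)c2OC)c(Oc2cc(OC)c(Oc3cc(OC)c(Oc4cc(OC)cc(OC)c4)c(OC)c3-c3c(OC)cc(OC)cc3OC)c(OC)c2)c(Oc2c(OC)cc(OC)c(-c3c(OC)cc(OC)cc3OC)c2OC)c1 | intermediate
21 | CNP0117322.0 (rings A to G as defined in the plan, all 22 oxygens not in ether bridges as free hydroxyls) | Oc1cc(O)cc(Oc2c(O)cc(Oc3c(O)cc(Oc4c(Oc5c(O)cc(O)c(-c6c(O)cc(O)cc6O)c5O)cc(O)cc4Oc4c(O)cc(O)c(-c5c(O)cc(O)cc5O)c4O)cc3O)c(-c3c(O)cc(O)cc3O)c2O)c1 | target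

**Step count and risks**

Total: 13 steps. Longest linear sequence: 11 steps (steps 1–7 and 10–13, from syringaldehyde); steps 8 and 9 form the side branch to 15.

Most likely to fail:

Step 6. Oxidative addition at bromides flanked by two methoxy groups is slow, while the di-ortho-methoxy boronic acid loses boron under the basic aqueous conditions, so the coupling may stall after one arylation. Fallback, from 9 back to 11, as a Negishi coupling: 1,3,5-trimethoxybenzene (COc1cc(OC)cc(OC)c1) is lithiated between two methoxy groups with n-BuLi in THF to (2,4,6-trimethoxyphenyl)lithium F1, which is transmetalated with ZnCl2 to (2,4,6-trimethoxyphenyl)zinc chloride F2. F2 (excess) is coupled with 9 using Pd2(dba)3 and RuPhos in THF at 65 °C to give 11. The zinc reagent cannot protodemetalate under anhydrous conditions, and the aldehyde of 9, flanked by two methoxy groups, should not add an arylzinc halide at this temperature.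

Step 10. Addition of the phenoxide to the carbon next to the perpendicular ring F may be so slow that decomposition of the electron-rich phenoxide competes at the temperature required. Fallback, from 13 back to 16, reversing the order of ether formation and biaryl coupling: 13 is condensed with the bromofluoroaldehyde 14 (Cs2CO3, DMSO, 90 °C), whose bromine is smaller than ring F and activates the fluoride inductively. This gives 3-bromo-4-(4-{2,6-bis[2,4,6-trimethoxy-3-(2,4,6-trimethoxyphenyl)phenoxy]-4-methoxyphenoxy}-2,6-dimethoxyphenoxy)-2,6-dimethoxybenzaldehyde F3, and ring F is then attached by Suzuki–Miyaura coupling of F3 with 10 (Pd(OAc)2, SPhos, K3PO4, toluene/H2O) to give 16.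

Step 4. Site selectivity may be lost: the ring D hydroxyl may be methylated alongside the arm phenols, or the reaction may stop at monomethylation. Fallback, from 6 back to 7, protecting all three phenols and then differentiating the esters:
- 6 is peracetylated (Ac2O, pyridine) to 2,6-bis(4-acetoxy-3-bromo-2,6-dimethoxyphenoxy)-4-methoxyphenyl acetate F4.
- The two arm acetates, esters of the more acidic and less hindered phenols, are removed with PhSH and catalytic imidazole in NMP to give 2,6-bis(3-bromo-4-hydroxy-2,6-dimethoxyphenoxy)-4-methoxyphenyl acetate F5.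
- The arm phenols are methylated under neutral Mitsunobu conditions (MeOH, PPh3, DIAD, THF), which avoid acetyl migration, to give 2,6-bis(3-bromo-2,4,6-trimethoxyphenoxy)-4-methoxyphenyl acetate F6.
- Methanolysis (K2CO3 cat., MeOH) frees the ring D phenol 7.

**Further compounds**

F1 | step 6 | (2,4,6-trimethoxyphenyl)lithium | [Li]c1c(OC)cc(OC)cc1OC
F2 | step 6 | (2,4,6-trimethoxyphenyl)zinc chloride | Cl[Zn]c1c(OC)cc(OC)cc1OC
F3 | step 10 | 3-bromo-4-(4-{2,6-bis[2,4,6-trimethoxy-3-(2,4,6-trimethoxyphenyl)phenoxy]-4-methoxyphenoxy}-2,6-dimethoxyphenoxy)-2,6-dimethoxybenzaldehyde | COc1cc(Oc2c(OC)cc(OC)c(-c3c(OC)cc(OC)cc3OC)c2OC)c(Oc2cc(OC)c(Oc3cc(OC)c(C=O)c(OC)c3Br)c(OC)c2)c(Oc2c(OC)cc(OC)c(-c3c(OC)cc(OC)cc3OC)c2OC)c1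
F4 | step 4 | 2,6-bis(4-acetoxy-3-bromo-2,6-dimethoxyphenoxy)-4-methoxyphenyl acetate | COc1cc(Oc2c(OC)cc(OC(C)=O)c(Br)c2OC)c(OC(C)=O)c(Oc2c(OC)cc(OC(C)=O)c(Br)c2OC)c1
F5 | step 4 | 2,6-bis(3-bromo-4-hydroxy-2,6-dimethoxyphenoxy)-4-methoxyphenyl acetate | COc1cc(Oc2c(OC)cc(O)c(Br)c2OC)c(OC(C)=O)c(Oc2c(OC)cc(O)c(Br)c2OC)c1
F6 | step 4 | 2,6-bis(3-bromo-2,4,6-trimethoxyphenoxy)-4-methoxyphenyl acetate | COc1cc(Oc2c(OC)cc(OC)c(Br)c2OC)c(OC(C)=O)c(Oc2c(OC)cc(OC)c(Br)c2OC)c1
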